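## Retrosynthetic overview

1. Ring labels: A = hydroxycyclopentane carrying isopropyl, B = cyclohexene, C = eight-membered ring, D = methylcyclopentane. The exocyclic methylene and the secondary alcohol are traced back to a tetracyclic enedione (ring C enone, ring A cyclopentanone).
2. Key disconnection, rings A and B together: a divalent-palladium cascade on a 1-isopropenylcyclobutanol tethered to the ring C enone. Semipinacol ring expansion of the four-membered ring gives the five-membered ring A; 6-endo insertion of the resulting neopentylpalladium into the enone and β-hydride elimination give ring B.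
3. Enabling feature: the methyl-bearing quaternary carbon of the A/B fusion lies between the carbinol carbon of ring A (an α-quaternary cyclopentanone one oxidation level up) and a ring B CH2. That CH2 is bonded to the B/C alkene carbon β to the methylene-bearing carbon of ring C (an enone β-carbon once =CH2 is =O).
4. The cascade precursor comes from a Mukaiyama–Michael union of the (S)-silyl enol ether of 3-isopropylcyclobutanone (ketene [2+2], asymmetric deprotonation) with an α-methylene bicyclic ketone, then Saegusa oxidation and isopropenyl addition.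
5. The bicyclic ketone comes from ring-closing metathesis (ring C) of a cyclopentane made from (S)-limonene (ring D by aldol ring contraction, directed hydrogenation) and (R)-3-bromo-2-methylpropanol. Ring order: D, C, cyclobutane appended, then A and B in one step.

Key step: step 22

Assumption: deprotonation of 3-isopropylcyclobutanone by lithium bis[(1S)-1-phenylethyl]amide is taken to give the (S)-silyl enol ether 24; if the sense is opposite, the (R,R)-amide is used.

Assumption: the isopropenyl nucleophile is taken to add to the cyclobutanone of 26 trans to the adjacent CH2 arm; this carbinol configuration is lost in step 22 but decides which rotamer gives the trans ring fusion (the other epimer would need chelating, non-donor conditions there).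

## Route

Step 1
Reactants: 1 (S)-(−)-limonene
Product: 2 (3S)-6-oxo-3-(prop-1-en-2-yl)heptanal
Conditions: O3 (1.0 equiv), CH2Cl2–MeOH, −78 °C; then Me2S, −78 °C → rt
Reagents that add atoms: ozone [O-][O+]=O
Why: Ozonolysis with one equivalent of ozone should cleave the electron-richer trisubstituted ring alkene faster than the 1,1-disubstituted isopropenyl group and leaves the stereocentre untouched.

Step 2
Reactants: 2 (3S)-6-oxo-3-(prop-1-en-2-yl)heptanal
Product: 3 (5R)-2-methyl-5-(prop-1-en-2-yl)cyclopent-1-ene-1-carbaldehyde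
Conditions: piperidine (cat.), AcOH (cat.), benzene, reflux (Dean–Stark)
Reagents that add atoms: none
Why: Amine/acid-catalysed intramolecular aldol condensation of the aldehyde α-carbon onto the methyl ketone closes ring D as the conjugated cyclopentenecarbaldehyde and keeps the non-enolisable stereocentre.

Step 3
Reactants: 3 (5R)-2-methyl-5-(prop-1-en-2-yl)cyclopent-1-ene-1-carbaldehyde
Product: 4 [(5R)-2-methyl-5-(prop-1-en-2-yl)cyclopent-1-en-1-yl]methanol
Conditions: NaBH4, CeCl3·7H2O, MeOH, 0 °C
Reagents that add atoms: none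
Why: Luche reduction should give clean 1,2-reduction of the enal to the allylic alcohol.

Step 4
Reactants: 4 [(5R)-2-methyl-5-(prop-1-en-2-yl)cyclopent-1-en-1-yl]methanol
Product: 5 (3R)-2-(bromomethyl)-1-methyl-3-(prop-1-en-2-yl)cyclopent-1-ene
Conditions: CBr4, PPh3, CH2Cl2, 0 °C
Reagents that add atoms: carbon tetrabromide BrC(Br)(Br)Br
Why: Appel bromination converts the primary allylic alcohol into the bromide under neutral conditions, and allylic transposition is disfavoured because the far alkene carbon is fully substituted.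

Step 5
Reactants: 6 (2R)-3-bromo-2-methylpropan-1-ol
Product: 7 [(2R)-3-bromo-2-methylpropoxy](tert-butyl)dimethylsilane
Conditions: TBSCl, imidazole, DMF, rt
Reagents that add atoms: tert-butyldimethylsilyl chloride CC(C)(C)[Si](C)(C)Cl
Why: Standard silylation protects the primary alcohol through the organometallic and hydrogenation steps; the stereocentre (the future ring C CH–CH3) comes from the chiral pool.

Step 6
Reactants: 7 [(2R)-3-bromo-2-methylpropoxy](tert-butyl)dimethylsilane; 5 (3R)-2-(bromomethyl)-1-methyl-3-(prop-1-en-2-yl)cyclopent-1-ene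
Product: 9 tert-butyldimethyl{[(2S)-2-methyl-4-[(5R)-2-methyl-5-(prop-1-en-2-yl)cyclopent-1-en-1-yl]butyl]oxy}silane, via Grignard reagent 8 (not isolated)
Conditions: 7, Mg, THF, reflux; then 5, Li2CuCl4 (3 mol %), THF, −78 → 0 °C
Reagents that add atoms: none
Why: Copper-catalysed Grignard cross-coupling at the primary allylic bromide (SN2, not SN2′, because the far alkene carbon is fully substituted) joins the side chain without touching either stereocentre.

Step 7
Reactants: 9 tert-butyldimethyl{[(2S)-2-methyl-4-[(5R)-2-methyl-5-(prop-1-en-2-yl)cyclopent-1-en-1-yl]butyl]oxy}silane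
Product: 10 2-[(1S)-2-[(3S)-4-{[tert-butyl(dimethyl)silyl]oxy}-3-methylbutyl]-3-methylcyclopent-2-en-1-yl]propane-1,2-diol (both epimers at the diol carbon)
Conditions: OsO4 (2 mol %), NMO, acetone–H2O, rt
Reagents that add atoms: N-methylmorpholine N-oxide C[N+]1([O-])CCOCC1; water O
Why: Catalytic dihydroxylation (Upjohn conditions) should take the unhindered 1,1-disubstituted alkene and leave the tetrasubstituted ring alkene; the new carbinol centre is removed in step 9.

Step 8
Reactants: 10 2-[(1S)-2-[(3S)-4-{[tert-butyl(dimethyl)silyl]oxy}-3-methylbutyl]-3-methylcyclopent-2-en-1-yl]propane-1,2-diol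
Product: 11 2-[(1S,2S,3S)-2-[(3S)-4-{[tert-butyl(dimethyl)silyl]oxy}-3-methylbutyl]-3-methylcyclopentyl]propane-1,2-diol
Conditions: [Ir(cod)(PCy3)(py)]PF6 (5 mol %), H2 (3 atm), CH2Cl2, rt
Reagents that add atoms: none
Why: Hydroxyl-directed hydrogenation with the cationic iridium catalyst [Ir(cod)(PCy3)(py)]PF6 should deliver both hydrogens from the face of the diol-bearing substituent, which sets the two new ring D stereocentres (methyl and side chain cis to each other, both trans to the oxygenated substituent).

Step 9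
Reactants: 11 2-[(1S,2S,3S)-2-[(3S)-4-{[tert-butyl(dimethyl)silyl]oxy}-3-methylbutyl]-3-methylcyclopentyl]propane-1,2-diol
Product: 12 1-[(1S,2S,3S)-2-[(3S)-4-{[tert-butyl(dimethyl)silyl]oxy}-3-methylbutyl]-3-methylcyclopentyl]ethan-1-one
Conditions: NaIO4, THF–H2O, 0 °C → rt
Reagents that add atoms: none
Why: Periodate glycol cleavage unmasks the methyl ketone whose carbonyl carbon becomes the methylene-bearing carbon of ring C.

Step 10
Reactants: 12 1-[(1S,2S,3S)-2-[(3S)-4-{[tert-butyl(dimethyl)silyl]oxy}-3-methylbutyl]-3-methylcyclopentyl]ethan-1-one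
Product: 13 1-[(1S,2S,3S)-2-[(3S)-4-hydroxy-3-methylbutyl]-3-methylcyclopentyl]ethan-1-one
Conditions: n-Bu4NF, THF, rt
Reagents that add atoms: none
Why: Fluoride desilylation frees the primary alcohol; the ring carbon next to the ketone is already in its preferred trans arrangement.

Step 11
Reactants: 13 1-[(1S,2S,3S)-2-[(3S)-4-hydroxy-3-methylbutyl]-3-methylcyclopentyl]ethan-1-one
Product: 14 (2S)-4-[(1S,2S,5S)-2-acetyl-5-methylcyclopentyl]-2-methylbutanal
Conditions: Dess–Martin periodinane, NaHCO3, CH2Cl2, 0 °C → rt
Reagents that add atoms: none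
Why: Buffered Dess–Martin oxidation should give the aldehyde without epimerising its α-stereocentre.

Step 12
Reactants: 14 (2S)-4-[(1S,2S,5S)-2-acetyl-5-methylcyclopentyl]-2-methylbutanal
Product: 15 1-[(1S,2S,3S)-3-methyl-2-[(3S)-3-methylpent-4-en-1-yl]cyclopentyl]ethan-1-one
Conditions: Ph3PCH3Br, KN(SiMe3)2, THF, −78 → 0 °C (1.05 equiv of ylide)
Reagents that add atoms: methyltriphenylphosphonium bromide C[P+](c1ccccc1)(c1ccccc1)c1ccccc1.[Br-]
Why: Wittig methylenation at low temperature should take the aldehyde much faster than the hindered methyl ketone.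

Step 13
Reactants: 15 1-[(1S,2S,3S)-3-methyl-2-[(3S)-3-methylpent-4-en-1-yl]cyclopentyl]ethan-1-one
Product: 17 1-[(1S,2S,3S)-3-methyl-2-[(3S)-3-methylpent-4-en-1-yl]cyclopentyl]prop-2-en-1-one, via Mannich base 16 (not isolated)
Conditions: LiN(SiMe3)2, THF, −78 °C; Eschenmoser's salt, −78 → 0 °C; then MeI, CH2Cl2; DBU, rt
Reagents that add atoms: Eschenmoser's salt C=[N+](C)C.[I-]
Why: Kinetic deprotonation at the methyl group, Mannich reaction and elimination of the quaternised amine give the vinyl ketone (α-methylenation of a methyl ketone) with no change at any stereocentre.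

Step 14
Reactants: 17 1-[(1S,2S,3S)-3-methyl-2-[(3S)-3-methylpent-4-en-1-yl]cyclopentyl]prop-2-en-1-one
Product: 18 (1S,3Z,5S,8S,9S)-5,9-dimethylbicyclo[6.3.0]undec-3-en-2-one
Conditions: second-generation Grubbs catalyst RuCl2(=CHPh)(H2IMes)(PCy3) (5 mol %), CH2Cl2 (2 mM), reflux
Reagents that add atoms: none
Why: Ring-closing metathesis of the enone alkene with the terminal alkene should close the eight-membered ring C as the (Z)-enone, the trans-1,2-disubstituted cyclopentane holding the two chains close.

Step 15
Reactants: 18 (1S,3Z,5S,8S,9S)-5,9-dimethylbicyclo[6.3.0]undec-3-en-2-one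
Product: 20 (1S,5S,8S,9S)-5,9-dimethyl-3-methylidenebicyclo[6.3.0]undecan-2-one, via Mannich base 19 (not isolated)
Conditions: LiBH(s-Bu)3, THF, −78 °C; Eschenmoser's salt, −78 °C → rt; then MeI, CH2Cl2; DBU, rt
Reagents that add atoms: Eschenmoser's salt C=[N+](C)C.[I-]
Why: Conjugate reduction forms the enolate regiospecifically at the former α-alkene carbon, and Mannich trapping with elimination installs the exocyclic methylene that serves as Michael acceptor in the fragment union.

Step 16
Reactants: 21 3-methylbut-1-ene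
Product: 22 2,2-dichloro-3-(propan-2-yl)cyclobutan-1-one (racemic)
Conditions: Cl3CCOCl, Zn–Cu couple, Et2O, 0 °C → rt (excess alkene, sealed vessel)
Reagents that add atoms: trichloroacetyl chloride ClC(=O)C(Cl)(Cl)Cl
Why: Thermal [2+2] cycloaddition of dichloroketene made in situ with the terminal alkene gives the cyclobutanone with the carbonyl carbon bonded to the CH2 terminus; the racemic product becomes achiral in step 17.

Step 17
Reactants: 22 2,2-dichloro-3-(propan-2-yl)cyclobutan-1-one
Product: 23 3-(propan-2-yl)cyclobutan-1-one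
Conditions: Zn, AcOH, rt → 60 °C
Reagents that add atoms: none
Why: Zinc reduction removes both α-chlorine atoms and gives the prochiral 3-substituted cyclobutanone.

Step 18
Reactants: 23 3-(propan-2-yl)cyclobutan-1-one
Product: 24 triethyl{[(3S)-3-(propan-2-yl)cyclobut-1-en-1-yl]oxy}silane
Conditions: (S,S)-bis(1-phenylethyl)amine, n-BuLi, Et3SiCl (internal quench), THF, −100 °C
Reagents that add atoms: chlorotriethylsilane CC[Si](Cl)(CC)CC
Why: Enantioselective deprotonation by the chiral lithium amide with internal silyl quench differentiates the two enantiotopic α-CH2 groups and so sets the isopropyl-bearing stereocentre of ring A as (S).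

Step 19
Reactants: 24 triethyl{[(3S)-3-(propan-2-yl)cyclobut-1-en-1-yl]oxy}silane; 20 (1S,5S,8S,9S)-5,9-dimethyl-3-methylidenebicyclo[6.3.0]undecan-2-one
Product: 25 (2S,3S)-2-{[(1S,5S,8S,9S)-5,9-dimethyl-2-[(triethylsilyl)oxy]bicyclo[6.3.0]undec-2-en-3-yl]methyl}-3-(propan-2-yl)cyclobutan-1-one
Conditions: Et3SiOTf (10 mol %), CH2Cl2, −78 °C
Reagents that add atoms: none
Why: Mukaiyama–Michael addition with silyl transfer: the silyloxycyclobutene should attack the CH2 terminus of the activated α-methylene ketone on its face anti to isopropyl, which sets the new cyclobutanone α-stereocentre trans to isopropyl and leaves the ring C carbonyl masked regiospecifically as its silyl enol ether.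

Step 20
Reactants: 25 (2S,3S)-2-{[(1S,5S,8S,9S)-5,9-dimethyl-2-[(triethylsilyl)oxy]bicyclo[6.3.0]undec-2-en-3-yl]methyl}-3-(propan-2-yl)cyclobutan-1-one
Product: 26 (2S,3S)-2-{[(1S,3Z,5S,8S,9S)-5,9-dimethyl-2-oxobicyclo[6.3.0]undec-3-en-3-yl]methyl}-3-(propan-2-yl)cyclobutan-1-one
Conditions: Pd(OAc)2 (15 mol %), O2 (1 atm), DMSO, 60 °C
Reagents that add atoms: none
Why: Saegusa–Ito oxidation of the regiodefined silyl enol ether should give the endocyclic 2-substituted cyclooctenone, β-hydride elimination into the ring being usual for 2-alkyl cycloalkanone enol ethers.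

Step 21
Reactants: 26 (2S,3S)-2-{[(1S,3Z,5S,8S,9S)-5,9-dimethyl-2-oxobicyclo[6.3.0]undec-3-en-3-yl]methyl}-3-(propan-2-yl)cyclobutan-1-one
Product: 27 (1R,2S,3S)-2-{[(1S,3Z,5S,8S,9S)-5,9-dimethyl-2-oxobicyclo[6.3.0]undec-3-en-3-yl]methyl}-3-(propan-2-yl)-1-(prop-1-en-2-yl)cyclobutan-1-ol
Conditions: CH2=C(CH3)MgBr, CeCl3, THF, −78 °C
Reagents that add atoms: isopropenylmagnesium bromide C=C(C)[Mg]Br
Why: Organocerium 1,2-addition should take the strained, far more electrophilic cyclobutanone in preference to the hindered, doubly α-branched enone; entry trans to the adjacent CH2 arm gives the (1R) carbinol, a centre that is destroyed again in step 22.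

Step 22
Reactants: 27 (1R,2S,3S)-2-{[(1S,3Z,5S,8S,9S)-5,9-dimethyl-2-oxobicyclo[6.3.0]undec-3-en-3-yl]methyl}-3-(propan-2-yl)-1-(prop-1-en-2-yl)cyclobutan-1-ol
Product: 28 tetracyclic enedione (ring A cyclopentanone and ring C enone; trans A/B fusion; all stereocentres as in the target)
Conditions: Pd(OCOCF3)2 (15 mol %), 1,4-benzoquinone (2 equiv), DMPU–THF (1:4), 45 °C
Reagents that add atoms: none
Why: Proposed new method: Pd(OCOCF3)2 coordinates the electron-rich isopropenyl group anti to the C1–C2 bond of the cyclobutanol; the substituted ring carbon C2 migrates to the internal alkene carbon (semipinacol 1,2-shift, four- to five-membered ring expansion that closes ring A as the cyclopentanone) and leaves a neopentyl σ-alkylpalladium without β-hydrogens; this adds across the tethered enone by 6-endo-trig migratory insertion at the β-carbon (closing ring B), and the palladium enolate, after O/C equilibration, loses the hydrogen on the B/C fusion carbon as in a Saegusa oxidation, benzoquinone returning zerovalent palladium to the divalent state. The closest known reaction type is the divalent-palladium ring expansion–olefin insertion cascade of 1-isopropenylcyclobutanols with a pendant styrene-type olefin, which gives angular-methyl hydrindanones; new here are the enone acceptor, the endo mode of insertion and the enolate-type elimination that restores the alkene. The new quaternary centre is set in the migration: C2 migrates with retention and attacks anti to palladium from the rotamer in which the palladium-bound CH2 lies over the unsubstituted ring CH2 and away from the hydroxyl (the donor co-solvent suppresses O–Pd chelation), which places the methyl group syn to the C2 arm and so gives the trans ring fusion. The step needs activation of the isopropenyl group over the electron-poor enone (electronic), 6-endo over 5-exo insertion (attack at the enone β-carbon forms no quaternary centre) and elimination into the eight-membered ring rather than toward the ring B CH2 (endocyclic preference of palladium enolates of 2-alkyl cycloalkanones).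

Step 23
Reactants: 28 tetracyclic enedione
Product: 29 tetracyclic hydroxy enone (ring A carbinol (R) with hydroxyl cis to the angular methyl)
Conditions: NaBH4, MeOH–CH2Cl2, −40 °C
Reagents that add atoms: none
Why: Borohydride should reduce the saturated cyclopentanone faster than the hindered ring C enone, and hydride attack anti to the adjacent angular methyl places the hydroxyl cis to that methyl, as in 17-keto steroid reductions.

Step 24
Reactants: 29 tetracyclic hydroxy enone
Product: 30 CNP0544018.1
Conditions: Cp2Ti(μ-CH2)(μ-Cl)AlMe2 (3 equiv), pyridine, THF–toluene, −40 °C → rt; aq. NaOH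
Reagents that add atoms: Tebbe reagent (chloride bridge drawn charge-separated and cyclopentadienyl rings σ-bonded) C[Al-]1(C)C[Ti]([Cl+]1)(C1C=CC=C1)C1C=CC=C1
Why: Tebbe methylenation with Cp2Ti(μ-CH2)(μ-Cl)AlMe2 should convert the hindered, enolisable enone carbonyl into the exocyclic methylene under non-basic conditions that leave the allylic stereocentre alone; excess reagent covers the free hydroxyl as its metal alkoxide, which returns on basic work-up.

## Compound list

1 | (S)-(−)-limonene | CC1=CC[C@H](CC1)C(C)=C | starting material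
2 | (3S)-6-oxo-3-(prop-1-en-2-yl)heptanal | O=CC[C@H](CCC(C)=O)C(C)=C | intermediate
3 | (5R)-2-methyl-5-(prop-1-en-2-yl)cyclopent-1-ene-1-carbaldehyde | O=CC1=C(C)CC[C@@H]1C(C)=C | intermediate
4 | [(5R)-2-methyl-5-(prop-1-en-2-yl)cyclopent-1-en-1-yl]methanol | OCC1=C(C)CC[C@@H]1C(C)=C | intermediate
5 | (3R)-2-(bromomethyl)-1-methyl-3-(prop-1-en-2-yl)cyclopent-1-ene | BrCC1=C(C)CC[C@@H]1C(C)=C | intermediate
6 | (2R)-3-bromo-2-methylpropan-1-ol | OC[C@@H](C)CBr | starting material
7 | [(2R)-3-bromo-2-methylpropoxy](tert-butyl)dimethylsilane | CC(C)(C)[Si](C)(C)OC[C@@H](C)CBr | intermediate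
8 | (2R)-3-{[tert-butyl(dimethyl)silyl]oxy}-2-methylpropylmagnesium bromide | CC(C)(C)[Si](C)(C)OC[C@@H](C)C[Mg]Br | intermediate
9 | tert-butyldimethyl{[(2S)-2-methyl-4-[(5R)-2-methyl-5-(prop-1-en-2-yl)cyclopent-1-en-1-yl]butyl]oxy}silane | CC(C)(C)[Si](C)(C)OC[C@@H](C)CCC1=C(C)CC[C@@H]1C(C)=C | intermediate
10 | 2-[(1S)-2-[(3S)-4-{[tert-butyl(dimethyl)silyl]oxy}-3-methylbutyl]-3-methylcyclopent-2-en-1-yl]propane-1,2-diol (both epimers at the diol carbon) | CC(C)(C)[Si](C)(C)OC[C@@H](C)CCC1=C(C)CC[C@@H]1C(C)(O)CO | intermediate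
11 | 2-[(1S,2S,3S)-2-[(3S)-4-{[tert-butyl(dimethyl)silyl]oxy}-3-methylbutyl]-3-methylcyclopentyl]propane-1,2-diol (both epimers at the diol carbon) | CC(C)(C)[Si](C)(C)OC[C@@H](C)CC[C@@H]1[C@@H](C(C)(O)CO)CC[C@@H]1C | intermediate
12 | 1-[(1S,2S,3S)-2-[(3S)-4-{[tert-butyl(dimethyl)silyl]oxy}-3-methylbutyl]-3-methylcyclopentyl]ethan-1-one | CC(C)(C)[Si](C)(C)OC[C@@H](C)CC[C@@H]1[C@@H](C(C)=O)CC[C@@H]1C | intermediate
13 | 1-[(1S,2S,3S)-2-[(3S)-4-hydroxy-3-methylbutyl]-3-methylcyclopentyl]ethan-1-one | OC[C@@H](C)CC[C@@H]1[C@@H](C(C)=O)CC[C@@H]1C | intermediate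
14 | (2S)-4-[(1S,2S,5S)-2-acetyl-5-methylcyclopentyl]-2-methylbutanal | O=C[C@@H](C)CC[C@@H]1[C@@H](C(C)=O)CC[C@@H]1C | intermediate
15 | 1-[(1S,2S,3S)-3-methyl-2-[(3S)-3-methylpent-4-en-1-yl]cyclopentyl]ethan-1-one | C=C[C@@H](C)CC[C@@H]1[C@@H](C(C)=O)CC[C@@H]1C | intermediate
16 | 3-(dimethylamino)-1-[(1S,2S,3S)-3-methyl-2-[(3S)-3-methylpent-4-en-1-yl]cyclopentyl]propan-1-one | C=C[C@@H](C)CC[C@@H]1[C@@H](C(=O)CCN(C)C)CC[C@@H]1C | intermediate
17 | 1-[(1S,2S,3S)-3-methyl-2-[(3S)-3-methylpent-4-en-1-yl]cyclopentyl]prop-2-en-1-one | C=C[C@@H](C)CC[C@@H]1[C@@H](C(=O)C=C)CC[C@@H]1C | intermediate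
18 | (1S,3Z,5S,8S,9S)-5,9-dimethylbicyclo[6.3.0]undec-3-en-2-one | O=C1/C=C\[C@@H](C)CC[C@@H]2[C@@H]1CC[C@@H]2C | intermediate
19 | (1S,5S,8S,9S)-3-[(dimethylamino)methyl]-5,9-dimethylbicyclo[6.3.0]undecan-2-one (both epimers at C3) | O=C1C(CN(C)C)C[C@@H](C)CC[C@@H]2[C@@H]1CC[C@@H]2C | intermediate
20 | (1S,5S,8S,9S)-5,9-dimethyl-3-methylidenebicyclo[6.3.0]undecan-2-one | O=C1C(=C)C[C@@H](C)CC[C@@H]2[C@@H]1CC[C@@H]2C | intermediate
21 | 3-methylbut-1-ene | C=CC(C)C | starting material
22 | 2,2-dichloro-3-(propan-2-yl)cyclobutan-1-one (racemic) | O=C1CC(C(C)C)C1(Cl)Cl | intermediate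
23 | 3-(propan-2-yl)cyclobutan-1-one | O=C1CC(C(C)C)C1 | intermediate
24 | triethyl{[(3S)-3-(propan-2-yl)cyclobut-1-en-1-yl]oxy}silane | CC[Si](CC)(CC)OC1=C[C@H](C(C)C)C1 | intermediate
25 | (2S,3S)-2-{[(1S,5S,8S,9S)-5,9-dimethyl-2-[(triethylsilyl)oxy]bicyclo[6.3.0]undec-2-en-3-yl]methyl}-3-(propan-2-yl)cyclobutan-1-one | CC[Si](CC)(CC)O/C1=C(\C[C@H]2[C@H](C(C)C)CC2=O)C[C@@H](C)CC[C@@H]3[C@@H]1CC[C@@H]3C | intermediate
26 | (2S,3S)-2-{[(1S,3Z,5S,8S,9S)-5,9-dimethyl-2-oxobicyclo[6.3.0]undec-3-en-3-yl]methyl}-3-(propan-2-yl)cyclobutan-1-one | O=C1/C(C[C@H]2[C@H](C(C)C)CC2=O)=C\[C@@H](C)CC[C@@H]3[C@@H]1CC[C@@H]3C | intermediate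
27 | (1R,2S,3S)-2-{[(1S,3Z,5S,8S,9S)-5,9-dimethyl-2-oxobicyclo[6.3.0]undec-3-en-3-yl]methyl}-3-(propan-2-yl)-1-(prop-1-en-2-yl)cyclobutan-1-ol | O=C1/C(C[C@H]2[C@H](C(C)C)C[C@]2(O)C(C)=C)=C\[C@@H](C)CC[C@@H]3[C@@H]1CC[C@@H]3C | intermediate
28 | tetracyclic enedione: target skeleton with C=O in place of the exocyclic methylene and of the carbinol; quaternary C–CH3 (R), isopropyl CH (S), A/B fusion CH (S), ring C CH–CH3 (S), C/D fusion carbons (S,S), ring D CH–CH3 (S) | O=C1C2=C(C[C@@]3(C)C(=O)C[C@@H](C(C)C)[C@@H]3C2)[C@@H](C)CC[C@@H]2[C@@H]1CC[C@@H]2C | intermediate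
29 | tetracyclic hydroxy enone: as 28 with the ring A ketone reduced to the (R) carbinol, hydroxyl cis to the angular methyl | O=C1C2=C(C[C@@]3(C)[C@H](O)C[C@@H](C(C)C)[C@@H]3C2)[C@@H](C)CC[C@@H]2[C@@H]1CC[C@@H]2C | intermediate
30 | CNP0544018.1 | C=C1C2=C(C[C@@]3(C)[C@H](O)C[C@@H](C(C)C)[C@@H]3C2)[C@@H](C)CC[C@@H]2[C@@H]1CC[C@@H]2C | target

## Step count and risks

Total steps: 24. Longest linear sequence: 20 steps (steps 1–4, 6–15 and 19–24, from 1).

Steps most likely to fail:

Step 22 (proposed method). The neopentylpalladium intermediate may be protonated, or may insert too slowly into the hindered enone. The palladium enolate may eliminate toward the ring B CH2 instead of into ring C. O–Pd chelation may favour the rotamer that leads to the cis ring fusion. The fallback uses known reaction types and sets out from 27. N-Bromosuccinimide (CH2Cl2–i-PrOH, −20 °C) should trigger a bromonium-induced semipinacol ring expansion to the bromomethyl cyclopentanone F1. Nickel-catalysed reductive conjugate addition of the primary alkyl bromide to the tethered enone in the presence of Et3SiCl (NiCl2(dme), neocuproine, Mn, DMF) should close ring B and give the silyl enol ether F2. Saegusa–Ito oxidation (Pd(OAc)2, O2, DMSO) should then give 28, where the route is rejoined.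

Step 21. Chemoselectivity may be lost through attack at the enone carbonyl, conjugate addition, or enolisation of the cyclobutanone. The fallback sets out from 25. The organocerium reagent (CH2=C(CH3)MgBr, CeCl3, THF, −78 °C) is added while the ring C carbonyl is still masked, which should give the tertiary alcohol F3. The silyl enol ether is then dehydrogenated without palladium by IBX·4-methoxypyridine N-oxide (DMSO, rt), which should give 27.

Step 14. Oligomerisation by cross-metathesis may compete with slow closure of the eight-membered ring at the electron-poor enone alkene. The fallback sets out from 12. LiN(i-Pr)2 and ClP(O)(OEt)2 (THF, −78 °C) should give the enol phosphate F4. Further LiN(i-Pr)2 should rearrange it (1,3-phosphorus shift from oxygen to carbon) to the β-keto phosphonate F5. n-Bu4NF should give the alcohol F6, and Dess–Martin oxidation the aldehyde F7. An intramolecular Horner–Wadsworth–Emmons reaction (LiCl, i-Pr2NEt, MeCN, high dilution) should close ring C and give 18.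

Further compounds
F1 | step 22 | bromomethyl cyclopentanone: (2R,3S,4S)-2-(bromomethyl)-2-methyl-4-(propan-2-yl)cyclopentan-1-one carrying at C3 the (5,9-dimethyl-2-oxobicyclo[6.3.0]undec-3-en-3-yl)methyl group of 27 | BrC[C@@]1(C)C(=O)C[C@@H](C(C)C)[C@@H]1C/C1=C/[C@@H](C)CC[C@@H]2[C@H](CC[C@@H]2C)C1=O
F2 | step 22 | tetracyclic triethylsilyl enol ether of the ring C ketone with ring B closed and the ring A ketone in place (both epimers at the new ring B CH) | CC[Si](CC)(CC)OC1=C2C(C[C@@]3(C)C(=O)C[C@@H](C(C)C)[C@@H]3C2)[C@@H](C)CC[C@@H]2[C@@H]1CC[C@@H]2C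
F3 | step 21 | (1R,2S,3S)-1-isopropenyl-cyclobutanol derived from 25 with the ring C carbonyl still masked as its triethylsilyl enol ether | CC[Si](CC)(CC)O/C1=C(\C[C@H]2[C@H](C(C)C)C[C@]2(O)C(C)=C)C[C@@H](C)CC[C@@H]3[C@@H]1CC[C@@H]3C
F4 | step 14 | diethyl enol phosphate of methyl ketone 12 | CC(C)(C)[Si](C)(C)OC[C@@H](C)CC[C@@H]1[C@@H](C(=C)OP(=O)(OCC)OCC)CC[C@@H]1C
F5 | step 14 | β-keto phosphonate of 12 (diethyl 2-oxo-2-cyclopentylethylphosphonate with the silyloxy side chain) | CC(C)(C)[Si](C)(C)OC[C@@H](C)CC[C@@H]1[C@@H](C(=O)CP(=O)(OCC)OCC)CC[C@@H]1C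
F6 | step 14 | β-keto phosphonate primary alcohol | OC[C@@H](C)CC[C@@H]1[C@@H](C(=O)CP(=O)(OCC)OCC)CC[C@@H]1C
F7 | step 14 | β-keto phosphonate aldehyde | O=C[C@@H](C)CC[C@@H]1[C@@H](C(=O)CP(=O)(OCC)OCC)CC[C@@H]1C
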